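## Retrosynthetic overview

1. Target 14 comes from α-aroyl lactone 11 by one hydrogenolysis, which takes the C7' ketone to CH2 and frees the phenol.
2. Lactone 11 comes from achiral enone 6 and zinc reagent 9. The lactone is the only ring that is built (both arenes are bought). It closes in one operation: C4–C5 by asymmetric conjugate addition, then C2–C3 by acylation of the resulting enolate.
3. Enabling feature: the ring atoms C5H2–O1–C2(=O), written as a metalated methyl carbonate, are nucleophilic at C5 and electrophilic at C2. The benzylic carbon C7' on C3, raised to an aryl ketone, polarises the C3=C4 alkene in the matching sense. It also tells the two nearly identical benzyl arms apart and makes C3–H acidic, so trans C3/C4 is the thermodynamic outcome.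
4. Enone 6 comes from aryl vinyl ketone 4 and methyl eugenol 5 by cross-metathesis. Ketone 4 comes from aldehyde 1, and reagent 9 from chloromethyl methyl carbonate 7.

Key step: step 7

The route is written for the phosphoramidite enantiomer that directs the transfer to the Re face of the enone β-carbon. A test reaction shows which one this is.

## Route

Step 1
Reactants: 1 3-hydroxy-4,5-dimethoxybenzaldehyde
Product: 2 3-(benzyloxy)-4,5-dimethoxybenzaldehyde
Conditions: BnBr, K2CO3, DMF, 23 °C
Reagents that add atoms: benzyl bromide, BrCc1ccccc1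
Why: Williamson ether synthesis on the only acidic OH; the benzyl group masks the phenol against the organometallic steps and leaves in the final hydrogenolysis at no extra cost.

Step 2
Reactants: 2 3-(benzyloxy)-4,5-dimethoxybenzaldehyde
Product: 3 1-[3-(benzyloxy)-4,5-dimethoxyphenyl]prop-2-en-1-ol (racemic)
Conditions: CH2=CHMgBr, THF, −78 to 0 °C; sat. aq. NH4Cl
Reagents that add atoms: vinylmagnesium bromide, C=C[Mg]Br
Why: Grignard 1,2-addition to an aryl aldehyde; the new carbinol centre is erased in step 3, so no control is needed.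

Step 3
Reactants: 3 1-[3-(benzyloxy)-4,5-dimethoxyphenyl]prop-2-en-1-ol
Product: 4 1-[3-(benzyloxy)-4,5-dimethoxyphenyl]prop-2-en-1-one
Conditions: Dess–Martin periodinane, CH2Cl2, 0 to 23 °C; used promptly
Reagents that add atoms: none
Why: Dess–Martin oxidation of a benzylic allylic alcohol is mild and neutral enough to deliver the polymerisation-prone aryl vinyl ketone without allylic transposition.

Step 4
Reactants: 4 1-[3-(benzyloxy)-4,5-dimethoxyphenyl]prop-2-en-1-one; 5 methyl eugenol (4-allyl-1,2-dimethoxybenzene)
Product: 6 (E)-1-[3-(benzyloxy)-4,5-dimethoxyphenyl]-4-(3,4-dimethoxyphenyl)but-2-en-1-one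
Conditions: second-generation Hoveyda–Grubbs catalyst (3 mol %), 1,4-benzoquinone (10 mol %), CH2Cl2, 40 °C
Reagents that add atoms: none
Why: Olefin cross-metathesis of a readily homodimerising allylarene with an electron-poor vinyl ketone favours the cross product as the E-enone, and benzoquinone should suppress ruthenium hydride-induced migration of the allyl double bond.

Step 5
Reactants: 7 chloromethyl methyl carbonate
Product: 8 iodomethyl methyl carbonate
Conditions: NaI, acetone, 23 °C, dark
Reagents that add atoms: sodium iodide, [Na+].[I-]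
Why: Finkelstein reaction at an activated O–CH2–Cl carbon, driven by precipitation of the chloride salt.

Step 6
Reactants: 8 iodomethyl methyl carbonate (2 equiv)
Product: 9 bis[(methoxycarbonyloxy)methyl]zinc
Conditions: Et2Zn (1 equiv), CH2Cl2, 0 °C, visible-light lamp; volatiles removed in vacuo; residue taken up in toluene under argon
Reagents that add atoms: diethylzinc, CC[Zn]CC
Why: Light-initiated iodine–zinc exchange, known for iodomethyl carboxylates, should give the carbonyl-chelated bis(acyloxymethyl)zinc, and full exchange with evaporation leaves no transferable ethyl group.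

Step 7
Reactants: 6 (E)-1-[3-(benzyloxy)-4,5-dimethoxyphenyl]-4-(3,4-dimethoxyphenyl)but-2-en-1-one; 9 bis[(methoxycarbonyloxy)methyl]zinc
Product: 11 (3S,4R)-3-[3-(benzyloxy)-4,5-dimethoxybenzoyl]-4-(3,4-dimethoxybenzyl)dihydrofuran-2(3H)-one, via zinc enolate 10 (not isolated)
Conditions: (CuOTf)2·C6H6 (2.5 mol %), phosphoramidite from BINOL and C2-symmetric bis(1-phenylethyl)amine (10 mol %; the unlike axis/amine diastereomer, enantiomer matched to the required C4 configuration), toluene, −30 to 23 °C; 1 M HCl
Reagents that add atoms: none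
Why: Proposed new method: the chiral monovalent copper–phosphoramidite complex should take one (methoxycarbonyloxy)methyl group from 9, bind the enone and deliver the CH2 carbon to the β-carbon (C4–C5 bond), and the zinc enolate 10 so formed then attacks its own carbonate carbonyl through C3 and expels methoxide (C2–C3 bond). The closest known reaction types are the copper-catalysed asymmetric conjugate addition of dialkylzincs to acyclic enones, the conjugate addition of (acyloxymethyl)zinc–copper reagents to enones and the tandem conjugate addition–Dieckmann trapping of zinc enolates by tethered esters; new is that donor carbon and acyl acceptor arrive in one C–O–C reagent. The single ring closes in the favoured 5-(enolexo)-exo-trig mode. C4 is set by the ligand, which should expose the Re face of the β-carbon, whereas C3 lies between two carbonyl groups and settles through its enolate into the trans (3S,4R) arrangement on the acidic quench. Regioselectivity is secured by the aroyl group, which makes C4 the only electrophilic and C3 the only nucleophilic alkene carbon. Chemoselectivity for C-acylation over 3-exo-tet displacement of the carbonate (cyclopropane) and over O-acylation (seven-membered enol carbonate) rests on the poor leaving-group quality of methyl carbonate at a saturated carbon and on the zinc chelate of the β-keto lactone as thermodynamic sink.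

Step 8
Reactants: 11 (3S,4R)-3-[3-(benzyloxy)-4,5-dimethoxybenzoyl]-4-(3,4-dimethoxybenzyl)dihydrofuran-2(3H)-one
Product: 14 (3R,4R)-4-(3,4-dimethoxybenzyl)-3-(3-hydroxy-4,5-dimethoxybenzyl)dihydrofuran-2(3H)-one, via phenol ketone 12 (not isolated), via benzylic carbinol 13 (not isolated)
Conditions: H2 (4 atm), Pd/C, AcOH, cat. HClO4, 23 °C
Reagents that add atoms: none
Why: Catalytic hydrogenolysis should cleave the aryl benzyl ether and take the electron-rich aryl ketone through the carbinol to CH2 without touching C3 or C4, as known for α-(hydroxybenzyl) lactones of this family; the C3 descriptor changes from S to R only because the substituent ranking changes.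

## Compound list

1 | 3-hydroxy-4,5-dimethoxybenzaldehyde | O=Cc1cc(O)c(OC)c(OC)c1 | starting material
2 | 3-(benzyloxy)-4,5-dimethoxybenzaldehyde | O=Cc1cc(OCc2ccccc2)c(OC)c(OC)c1 | intermediate
3 | 1-[3-(benzyloxy)-4,5-dimethoxyphenyl]prop-2-en-1-ol (racemic) | C=CC(O)c1cc(OCc2ccccc2)c(OC)c(OC)c1 | intermediate
4 | 1-[3-(benzyloxy)-4,5-dimethoxyphenyl]prop-2-en-1-one | C=CC(=O)c1cc(OCc2ccccc2)c(OC)c(OC)c1 | intermediate
5 | methyl eugenol (4-allyl-1,2-dimethoxybenzene) | C=CCc1ccc(OC)c(OC)c1 | starting material
6 | (E)-1-[3-(benzyloxy)-4,5-dimethoxyphenyl]-4-(3,4-dimethoxyphenyl)but-2-en-1-one | COc1ccc(C/C=C/C(=O)c2cc(OCc3ccccc3)c(OC)c(OC)c2)cc1OC | intermediate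
7 | chloromethyl methyl carbonate | COC(=O)OCCl | starting material
8 | iodomethyl methyl carbonate | COC(=O)OCI | intermediate
9 | bis[(methoxycarbonyloxy)methyl]zinc | COC(=O)OC[Zn]COC(=O)OC | intermediate
10 | [(methoxycarbonyloxy)methyl]zinc (Z)-enolate of (R)-1-[3-(benzyloxy)-4,5-dimethoxyphenyl]-4-(3,4-dimethoxyphenyl)-3-[(methoxycarbonyloxy)methyl]butan-1-one | COC(=O)OC[C@H](Cc1ccc(OC)c(OC)c1)/C=C(\O[Zn]COC(=O)OC)c1cc(OCc2ccccc2)c(OC)c(OC)c1 | intermediate (not isolated)
11 | (3S,4R)-3-[3-(benzyloxy)-4,5-dimethoxybenzoyl]-4-(3,4-dimethoxybenzyl)dihydrofuran-2(3H)-one | COc1ccc(C[C@H]2COC(=O)[C@@H]2C(=O)c2cc(OCc3ccccc3)c(OC)c(OC)c2)cc1OC | intermediate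
12 | (3S,4R)-4-(3,4-dimethoxybenzyl)-3-(3-hydroxy-4,5-dimethoxybenzoyl)dihydrofuran-2(3H)-one | COc1ccc(C[C@H]2COC(=O)[C@@H]2C(=O)c2cc(O)c(OC)c(OC)c2)cc1OC | intermediate (not isolated)
13 | (3S,4R)-4-(3,4-dimethoxybenzyl)-3-[hydroxy(3-hydroxy-4,5-dimethoxyphenyl)methyl]dihydrofuran-2(3H)-one, both carbinol epimers | COc1ccc(C[C@H]2COC(=O)[C@@H]2C(O)c2cc(O)c(OC)c(OC)c2)cc1OC | intermediate (not isolated)
14 | (3R,4R)-4-(3,4-dimethoxybenzyl)-3-(3-hydroxy-4,5-dimethoxybenzyl)dihydrofuran-2(3H)-one | COc1ccc(C[C@H]2COC(=O)[C@@H]2Cc2cc(O)c(OC)c(OC)c2)cc1OC | target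

## Step count and risks

Total step count: 8. Longest linear sequence: 6 (steps 1, 2, 3, 4, 7, 8).

**Risk 1, step 7.**
- What may go wrong: the oxygenated methyl group may transfer sluggishly from zinc to copper. Facial selectivity on this acyclic enone may be poor. The enone double bond may migrate toward ring A before addition, or the sequence may stall at the open-chain stage.
- Fallback (known chemistry): it sets out from 5 and 2 and comes back at 14.
- Methyl eugenol 5 undergoes (2+2) cycloaddition with dichloroketene (Cl3CCOCl, Zn–Cu couple, Et2O) to give 2,2-dichloro-3-(3,4-dimethoxybenzyl)cyclobutan-1-one F1.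
- Reductive dechlorination (Zn, AcOH) gives 3-(3,4-dimethoxybenzyl)cyclobutan-1-one F2.
- An enantioselective Baeyer–Villiger desymmetrisation (monooxygenase whole cells, or a chiral phosphoric acid with H2O2) gives (R)-4-(3,4-dimethoxybenzyl)dihydrofuran-2(3H)-one F3.
- The lithium enolate of F3 (LiN(iPr)2, THF, −78 °C) adds to aldehyde 2 anti to the C4 substituent. This gives the aldol (3S,4R)-3-{[3-(benzyloxy)-4,5-dimethoxyphenyl](hydroxy)methyl}-4-(3,4-dimethoxybenzyl)dihydrofuran-2(3H)-one F4.
- Hydrogenolysis of F4 (H2, Pd/C, AcOH) gives 14.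

**Risk 2, step 6.**
- What may go wrong: the exchange may be incomplete, leaving ethyl groups on zinc that would compete in the transfer. The reagent may also decompose in a carbenoid manner during concentration.
- Fallback: it replaces halogen–metal exchange by oxidative insertion, sets out from 8 and comes back at 11.
- Zinc dust (activated with BrCH2CH2Br and Me3SiCl, THF, 10 °C) inserts into the C–I bond, as known for iodomethyl pivalate, to give (methoxycarbonyloxy)methylzinc iodide F5.
- Me3SiCH2Li at −78 °C converts F5 into the mixed reagent [(methoxycarbonyloxy)methyl][(trimethylsilyl)methyl]zinc F6, whose silylmethyl group does not transfer.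
- F6 takes the place of 9 under the conditions of step 7 and should give 11.

**Risk 3, step 8.**
- What may go wrong: the reduction may stall at the carbinol stage. Acid-induced dehydration to the benzylidene lactone, followed by hydrogen delivery from the less hindered face, would erode the C3 configuration.
- Fallback: it replaces surface hydrogenolysis by hydride and ionic reduction, sets out from 11 and comes back at 14.
- NaBH4 (MeOH, −20 °C) reduces the ketone to the carbinol F4 described above.
- Et3SiH with BF3·OEt2 (CH2Cl2, −40 to 0 °C) removes the benzylic hydroxyl group through the aryl-stabilised cation. This gives (3R,4R)-3-[3-(benzyloxy)-4,5-dimethoxybenzyl]-4-(3,4-dimethoxybenzyl)dihydrofuran-2(3H)-one F7.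
- Any cis isomer is equilibrated to trans with DBU in toluene, and neutral hydrogenolysis (H2, Pd/C, EtOAc) frees the phenol to give 14.

Further compounds
F1 | step 7 | 2,2-dichloro-3-(3,4-dimethoxybenzyl)cyclobutan-1-one (racemic) | O=C1CC(Cc2ccc(OC)c(OC)c2)C1(Cl)Cl
F2 | step 7 | 3-(3,4-dimethoxybenzyl)cyclobutan-1-one | O=C1CC(Cc2ccc(OC)c(OC)c2)C1
F3 | step 7 | (R)-4-(3,4-dimethoxybenzyl)dihydrofuran-2(3H)-one | COc1ccc(C[C@H]2COC(=O)C2)cc1OC
F4 | step 7 | (3S,4R)-3-{[3-(benzyloxy)-4,5-dimethoxyphenyl](hydroxy)methyl}-4-(3,4-dimethoxybenzyl)dihydrofuran-2(3H)-one, both carbinol epimers | COc1ccc(C[C@H]2COC(=O)[C@@H]2C(O)c2cc(OCc3ccccc3)c(OC)c(OC)c2)cc1OC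
F5 | step 6 | (methoxycarbonyloxy)methylzinc iodide | COC(=O)OC[Zn]I
F6 | step 6 | [(methoxycarbonyloxy)methyl][(trimethylsilyl)methyl]zinc | COC(=O)OC[Zn]C[Si](C)(C)C
F7 | step 8 | (3R,4R)-3-[3-(benzyloxy)-4,5-dimethoxybenzyl]-4-(3,4-dimethoxybenzyl)dihydrofuran-2(3H)-one | COc1ccc(C[C@H]2COC(=O)[C@@H]2Cc2cc(OCc3ccccc3)c(OC)c(OC)c2)cc1OC
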